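**Assumption:** (+)-larixol and 2-methyl-2-vinyl-1,3-dioxolane are bought; labdane numbering is used (C18 = 4α-carbon, C19 = 4β-methyl), with 10-CH3 β and 5-H, 9-H α in every compound.

## Retrosynthetic overview

1. Target 25 ⇐ bis-lactone 22: the 18,6α-γ-lactone is the only protecting group for 6α-OH and the C18 acid and is opened last.
2. Butenolide of 22 ⇐ α-hydroxy ketone 20 + Ph3P=C=C=O; 20 ⇐ (E)-alkenyl iodide 14 + (R)-epoxy ketal 17 (C14–C15, new nickel-catalysed reductive epoxide/alkenyl iodide coupling).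
3. 14 ⇐ alkyne 12 (carboalumination sets 13E) ⇐ methyl ketone 8 (alkyne formation, then hydration of the 8(17)-alkene sets C8).
4. 8 ⇐ (+)-larixol 1: permanganate trimming of the side chain, then Barton nitrite photolysis from 6α-OH oxidises the 4α-methyl (sets C4).
5. Ring order: rings A and B come from larixol; the γ-lactone ring (C18–O6) is closed third, the butenolide fourth, and the γ-lactone is reopened at the end.

## Route

Step 1
Reactants: 1 (+)-larixol [(13S)-labda-8(17),14-diene-6α,13-diol]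
Product: 2 6α-hydroxy-14,15-dinorlabd-8(17)-en-13-one
Conditions: KMnO4 (4.5 equiv), BnEt3NCl (cat.), CH2Cl2/H2O, 0 → 20 °C
Reagents that add atoms: none
Why: Permanganate degradation of the tertiary vinyl carbinol (alkene cleavage, then oxidative decarboxylation of the α-hydroxy acid) removes C14 and C15 and leaves the C13 methyl ketone, while the hindered 8(17)-methylene and the 6α-carbinol react more slowly and no stereocentre is touched.

Step 2
Reactants: 2 6α-hydroxy-14,15-dinorlabd-8(17)-en-13-one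
Product: 3 13-oxo-14,15-dinorlabd-8(17)-en-6α-yl nitrite
Conditions: t-BuONO (10 equiv), CH2Cl2, 20 °C, dark
Reagents that add atoms: tert-butyl nitrite, CC(C)(C)ON=O
Why: Transnitrosation from tert-butyl nitrite converts the only hydroxyl into the nitrite ester needed for the Barton reaction without an electrophilic reagent that would attack the alkene.

Step 3
Reactants: 3 13-oxo-14,15-dinorlabd-8(17)-en-6α-yl nitrite
Product: 5 (E)-oxime of 6α-hydroxy-13-oxo-14,15-dinorlabd-8(17)-en-18-al (4β-CH3 kept), via 18-nitroso compound 4 (not isolated)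
Conditions: hν (365 nm), benzene, 15 °C; then i-PrOH, 60 °C
Reagents that add atoms: none
Why: Barton nitrite photolysis, in which the equatorial 6α-alkoxyl radical lies about 2.5 Å from the equatorial 4α-methyl (C18) but about 3.5 Å from the axial 4β-methyl, so 1,5-hydrogen transfer through a six-membered transition state occurs only at C18 and NO recombination then tautomerisation give the oxime, which sets C4 with the oxidised carbon α and the methyl β; 365 nm light excites the nitrite and not the ketone.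

Step 4
Reactants: 5 (E)-oxime of 6α-hydroxy-13-oxo-14,15-dinorlabd-8(17)-en-18-al
Product: 7 6α,18-epoxy-18-hydroxy-14,15-dinorlabd-8(17)-en-13-one (lactol; both C18 epimers), via hydroxy aldehyde 6 (not isolated)
Conditions: NaNO2, AcOH/H2O/THF, 5 °C
Reagents that add atoms: sodium nitrite, [Na+].[O-]N=O
Why: Nitrosative deoximation (the classical follow-up of the Barton reaction) frees the neopentyl aldehyde, which the peri 6α-hydroxyl traps as the five-membered lactol.

Step 5
Reactants: 7 6α,18-epoxy-18-hydroxy-14,15-dinorlabd-8(17)-en-13-one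
Product: 8 13-oxo-14,15-dinorlabd-8(17)-en-18,6α-olide
Conditions: TEMPO (10 mol %), PhI(OAc)2 (1.5 equiv), CH2Cl2, 20 °C
Reagents that add atoms: none
Why: Oxoammonium (TEMPO) oxidation of the lactol gives the γ-lactone, which from here on masks both the 6α-hydroxyl and the C18 carboxyl, and alkene and ketone are inert to it.

Step 6
Reactants: 8 13-oxo-14,15-dinorlabd-8(17)-en-18,6α-olide
Product: 11 15,16-dinorlabd-8(17)-en-13-yn-18,6α-olide (terminal alkyne; its CH is C14 from here on), via enol phosphate 9 (not isolated), via lithium acetylide 10 (not isolated)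
Conditions: LiN(i-Pr)2 (1.1 equiv), THF, −78 °C; ClP(O)(OEt)2, −78 → 20 °C; LiN(i-Pr)2 (2.3 equiv), −78 → 20 °C; H2O
Reagents that add atoms: none
Why: Negishi's methyl ketone to terminal alkyne conversion (kinetic deprotonation on the methyl side, O-phosphorylation, E2 elimination) works here because the lactone has no α-hydrogen and no free hydroxyl is present.

Step 7
Reactants: 11 15,16-dinorlabd-8(17)-en-13-yn-18,6α-olide
Product: 12 8α-hydroxy-15,16-dinorlabd-13-yn-18,6α-olide (8β-CH3)
Conditions: Co(acac)2 (20 mol %), PhSiH3 (2.5 equiv), O2 (1 atm), THF, 20 °C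
Reagents that add atoms: dioxygen, O=O
Why: Mukaiyama hydration (hydrogen-atom transfer from a cobalt hydride to the 1,1-disubstituted alkene, then O2 capture) gives the Markovnikov tertiary alcohol, and the planar C8 radical is trapped on the α face because the β (axial) face is blocked by the 1,3-related angular C10 methyl, which sets 8α-OH/8β-CH3; the terminal alkyne is a much poorer hydrogen-atom acceptor.

Step 8
Reactants: 12 8α-hydroxy-15,16-dinorlabd-13-yn-18,6α-olide
Product: 14 (13E)-8α-hydroxy-14-iodo-15-norlabd-13-en-18,6α-olide, via alkenylalane 13 (not isolated)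
Conditions: AlMe3 (3 equiv), Cp2ZrCl2 (0.5 equiv), CH2Cl2, 0 → 20 °C; I2, THF, −30 → 0 °C; H2O
Reagents that add atoms: trimethylaluminium, C[Al](C)C; iodine, II
Why: Negishi zirconium-catalysed carboalumination adds CH3 and Al syn with Al at the terminus, and iodinolysis with retention gives the (E)-2-methylalkenyl iodide, which sets the 13E geometry (the free tertiary hydroxyl only consumes one equivalent of AlMe3).

Step 9
Reactants: 15 2-methyl-2-vinyl-1,3-dioxolane
Product: 16 rac-2-methyl-2-(oxiran-2-yl)-1,3-dioxolane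
Conditions: mCPBA, NaHCO3, CH2Cl2, 40 °C
Reagents that add atoms: 3-chloroperbenzoic acid, OOC(=O)c1cccc(Cl)c1
Why: Prilezhaev epoxidation of the vinyl group, with the ketal stable under the buffered conditions.

Step 10
Reactants: 16 rac-2-methyl-2-(oxiran-2-yl)-1,3-dioxolane
Product: 17 (R)-2-methyl-2-(oxiran-2-yl)-1,3-dioxolane
Conditions: (S,S)-Co(salen)(OAc) (0.5 mol %; salen = N,N′-bis(3,5-di-tert-butylsalicylidene)-1,2-cyclohexanediaminate), H2O (0.55 equiv), 0 → 20 °C; distil
Reagents that add atoms: none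
Why: Jacobsen hydrolytic kinetic resolution, in which the chiral cobalt–salen complex hydrolyses the (S)-epoxide and leaves the (R)-epoxide (the same spatial series as (R)-methyl glycidate), which is distilled from the diol and whose configuration is checked by chiral GC, the mirror-image complex being used if the sense is found reversed.

Step 11
Reactants: 14 (13E)-8α-hydroxy-14-iodo-15-norlabd-13-en-18,6α-olide; 17 (R)-2-methyl-2-(oxiran-2-yl)-1,3-dioxolane
Product: 19 (13E)-8α-hydroxy-15-[(R)-hydroxy(2-methyl-1,3-dioxolan-2-yl)methyl]labd-13-en-18,6α-olide, via iodohydrin 18 (not isolated)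
Conditions: NiI2 (10 mol %), 4,4′-di-tert-butyl-2,2′-bipyridine (10 mol %), NaI (0.5 equiv), Et3N·HCl (1.5 equiv), Zn (2.5 equiv), DMPU, 25 °C
Reagents that add atoms: none
Why: Proposed new method: a nickel-catalysed, iodide-co-catalysed reductive cross-electrophile coupling in which NaI/Et3N·HCl open the epoxide at its CH2 terminus to iodohydrin 18, zerovalent nickel–bipyridine adds oxidatively to the alkenyl C–I bond with retention of the E geometry, the primary alkyl radical generated from 18 is captured by the alkenylnickel species and reductive elimination forms C14–C15 while Zn turns the nickel over, so the carbinol C–O bond is never broken and the R centre of 17 is carried into 19, and lactone, tertiary alcohol and ketal tolerate the mild medium; the closest known reaction type is the nickel-catalysed reductive coupling of terminal epoxides with aryl halides and of alkyl iodides with alkenyl halides, which has not been shown for a 2,2-disubstituted alkenyl iodide joined to an enantiopure ketal-bearing epoxide.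

Step 12
Reactants: 19 (13E)-8α-hydroxy-15-[(R)-hydroxy(2-methyl-1,3-dioxolan-2-yl)methyl]labd-13-en-18,6α-olide
Product: 20 (13E)-8α-hydroxy-15-[(1R)-1-hydroxy-2-oxopropyl]labd-13-en-18,6α-olide
Conditions: 1 M aq. HCl, THF, 30 °C
Reagents that add atoms: water, O
Why: Acid-catalysed ketal hydrolysis unmasks the methyl ketone, and dilute acid at 30 °C leaves the lactone, the tertiary alcohol and the trisubstituted alkene alone and does not enolise the α-ketol, so the carbinol configuration is kept.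

Step 13
Reactants: 20 (13E)-8α-hydroxy-15-[(1R)-1-hydroxy-2-oxopropyl]labd-13-en-18,6α-olide
Product: 22 (13E)-8α-hydroxy-15-[(2R)-3-methyl-5-oxo-2,5-dihydrofuran-2-yl]labd-13-en-18,6α-olide, via ylide ester 21 (not isolated)
Conditions: Ph3P=C=C=O (1.3 equiv), toluene, 80 °C
Reagents that add atoms: (triphenylphosphoranylidene)ketene, O=C=C=P(c1ccccc1)(c1ccccc1)c1ccccc1
Why: Bestmann ylide annulation, in which the ketenylidene phosphorane acylates the secondary α-ketol hydroxyl (the tertiary 8-OH does not react) and the ester ylide closes by intramolecular Wittig reaction on the methyl ketone to the 4-methylbutenolide without touching the carbinol stereocentre.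

Step 14
Reactants: 22 (13E)-8α-hydroxy-15-[(2R)-3-methyl-5-oxo-2,5-dihydrofuran-2-yl]labd-13-en-18,6α-olide
Product: 25 (13E)-6α,8α-dihydroxy-15-[(2R)-3-methyl-5-oxo-2,5-dihydrofuran-2-yl]labd-13-en-18-oic acid (the target), via dilithium salt 23 (not isolated), via seco diacid 24 (not isolated)
Conditions: LiOH (5 equiv), THF/H2O, 0 → 40 °C; then 0.5 M aq. HCl to pH 3, 0 °C
Reagents that add atoms: lithium hydroxide, [Li+].[OH-]
Why: Saponification opens the unhindered butenolide at 0 °C (before its γ-hydrogen can be removed) and the hindered peri lactone on warming, and on mild acidification only the (Z)-4-hydroxy-2-enoic acid recloses spontaneously to the butenolide while the strained 18,6α-lactone stays open, with no stereocentre involved.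

## Compound list

1 | (+)-larixol, (13S)-labda-8(17),14-diene-6α,13-diol | C=C[C@@](C)(O)CC[C@@H]1[C@@]2(C)CCCC(C)(C)[C@@H]2[C@@H](O)CC1=C | starting material
2 | 6α-hydroxy-14,15-dinorlabd-8(17)-en-13-one | CC(=O)CC[C@@H]1[C@@]2(C)CCCC(C)(C)[C@@H]2[C@@H](O)CC1=C | intermediate
3 | 13-oxo-14,15-dinorlabd-8(17)-en-6α-yl nitrite | CC(=O)CC[C@@H]1[C@@]2(C)CCCC(C)(C)[C@@H]2[C@@H](ON=O)CC1=C | intermediate
4 | 6α-hydroxy-18-nitroso-14,15-dinorlabd-8(17)-en-13-one (4α-CH2NO, 4β-CH3) | CC(=O)CC[C@@H]1[C@@]2(C)CCC[C@@](C)(CN=O)[C@@H]2[C@@H](O)CC1=C | intermediate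
5 | (E)-oxime of 6α-hydroxy-13-oxo-14,15-dinorlabd-8(17)-en-18-al | CC(=O)CC[C@@H]1[C@@]2(C)CCC[C@@](C)(/C=N/O)[C@@H]2[C@@H](O)CC1=C | intermediate
6 | 6α-hydroxy-13-oxo-14,15-dinorlabd-8(17)-en-18-al | CC(=O)CC[C@@H]1[C@@]2(C)CCC[C@@](C)(C=O)[C@@H]2[C@@H](O)CC1=C | intermediate
7 | 6α,18-epoxy-18-hydroxy-14,15-dinorlabd-8(17)-en-13-one (lactol, C18 epimers) | CC(=O)CC[C@@H]1[C@@]2(C)CCC[C@@](C)(C3O)[C@@H]2[C@@H](O3)CC1=C | intermediate
8 | 13-oxo-14,15-dinorlabd-8(17)-en-18,6α-olide | CC(=O)CC[C@@H]1[C@@]2(C)CCC[C@@](C)(C3=O)[C@@H]2[C@@H](O3)CC1=C | intermediate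
9 | 13-(diethoxyphosphoryloxy)-15,16-dinorlabda-8(17),13-dien-18,6α-olide (enol phosphate) | C=C(OP(=O)(OCC)OCC)CC[C@@H]1[C@@]2(C)CCC[C@@](C)(C3=O)[C@@H]2[C@@H](O3)CC1=C | intermediate
10 | lithium acetylide of 15,16-dinorlabd-8(17)-en-13-yn-18,6α-olide | [Li]C#CCC[C@@H]1[C@@]2(C)CCC[C@@](C)(C3=O)[C@@H]2[C@@H](O3)CC1=C | intermediate
11 | 15,16-dinorlabd-8(17)-en-13-yn-18,6α-olide | C#CCC[C@@H]1[C@@]2(C)CCC[C@@](C)(C3=O)[C@@H]2[C@@H](O3)CC1=C | intermediate
12 | 8α-hydroxy-15,16-dinorlabd-13-yn-18,6α-olide (8β-CH3) | C#CCC[C@@H]1[C@@]2(C)CCC[C@@](C)(C3=O)[C@@H]2[C@@H](O3)C[C@@]1(C)O | intermediate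
13 | (13E)-14-(dimethylalumanyl)-15-norlabd-13-en-18,6α-olide, 8α-O-dimethylaluminium alkoxide | C[Al](C)/C=C(\C)CC[C@@H]1[C@@]2(C)CCC[C@@](C)(C3=O)[C@@H]2[C@@H](O3)C[C@@]1(C)O[Al](C)C | intermediate
14 | (13E)-8α-hydroxy-14-iodo-15-norlabd-13-en-18,6α-olide | I/C=C(\C)CC[C@@H]1[C@@]2(C)CCC[C@@](C)(C3=O)[C@@H]2[C@@H](O3)C[C@@]1(C)O | intermediate
15 | 2-methyl-2-vinyl-1,3-dioxolane | C=CC1(C)OCCO1 | starting material
16 | rac-2-methyl-2-(oxiran-2-yl)-1,3-dioxolane | CC1(OCCO1)C1CO1 | intermediate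
17 | (R)-2-methyl-2-(oxiran-2-yl)-1,3-dioxolane | CC1(OCCO1)[C@H]1CO1 | intermediate
18 | (S)-2-iodo-1-(2-methyl-1,3-dioxolan-2-yl)ethan-1-ol | CC1(OCCO1)[C@H](O)CI | intermediate
19 | (13E)-8α-hydroxy-15-[(R)-hydroxy(2-methyl-1,3-dioxolan-2-yl)methyl]labd-13-en-18,6α-olide | CC1(OCCO1)[C@H](O)C/C=C(\C)CC[C@@H]1[C@@]2(C)CCC[C@@](C)(C3=O)[C@@H]2[C@@H](O3)C[C@@]1(C)O | intermediate
20 | (13E)-8α-hydroxy-15-[(1R)-1-hydroxy-2-oxopropyl]labd-13-en-18,6α-olide | CC(=O)[C@H](O)C/C=C(\C)CC[C@@H]1[C@@]2(C)CCC[C@@](C)(C3=O)[C@@H]2[C@@H](O3)C[C@@]1(C)O | intermediate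
21 | (triphenylphosphoranylidene)acetate ester of 20 at the side-chain hydroxyl | CC(=O)[C@H](OC(=O)C=P(c1ccccc1)(c1ccccc1)c1ccccc1)C/C=C(\C)CC[C@@H]1[C@@]2(C)CCC[C@@](C)(C3=O)[C@@H]2[C@@H](O3)C[C@@]1(C)O | intermediate
22 | (13E)-8α-hydroxy-15-[(2R)-3-methyl-5-oxo-2,5-dihydrofuran-2-yl]labd-13-en-18,6α-olide | CC1=CC(=O)O[C@@H]1C/C=C(\C)CC[C@@H]1[C@@]2(C)CCC[C@@](C)(C3=O)[C@@H]2[C@@H](O3)C[C@@]1(C)O | intermediate
23 | dilithium salt of the doubly ring-opened hydroxy diacid | [Li+].[Li+].C/C(=C/C(=O)[O-])[C@H](O)C/C=C(\C)CC[C@@H]1[C@@]2(C)CCC[C@@](C)(C(=O)[O-])[C@@H]2[C@@H](O)C[C@@]1(C)O | intermediate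
24 | seco diacid with the (Z)-4-hydroxy-3-methylbut-2-enoic acid terminus | C/C(=C/C(=O)O)[C@H](O)C/C=C(\C)CC[C@@H]1[C@@]2(C)CCC[C@@](C)(C(=O)O)[C@@H]2[C@@H](O)C[C@@]1(C)O | intermediate
25 | (13E)-6α,8α-dihydroxy-15-[(2R)-3-methyl-5-oxo-2,5-dihydrofuran-2-yl]labd-13-en-18-oic acid (4α-CO2H, 4β-CH3, 8β-CH3) | CC1=CC(=O)O[C@@H]1C/C=C(\C)CC[C@@H]1[C@@]2(C)CCC[C@@](C)(C(=O)O)[C@@H]2[C@@H](O)C[C@@]1(C)O | target

## Step count and risks

Total step count: 14. Longest linear sequence: 12 (steps 1–8 and 11–14).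

The three steps most likely to fail:

**Step 11 (the proposed new coupling).** Risks are homocoupling or reduction of the alkenyl iodide and slow turnover with the hindered iodohydrin. The fallback is known chemistry and sets out from alkynol 12. Carboalumination as in step 8 gives alane 13, the volatiles are removed, and n-BuLi (hexane/THF, −78 °C) converts it into the lithium alkenyl(butyl)dimethylaluminate F1. F1 opens epoxide 17 at the CH2 terminus (0 → 20 °C) in the established alkenylalanate/epoxide manner of the Negishi carboalumination sequence and gives the homoallylic alcohol after aqueous work-up. The fallback comes back to the route at 19.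

**Step 3 (Barton photolysis).** Risks are low conversion to the oxime and loss through alkoxyl-radical fragmentation. The fallback sets out from 2 and replaces NO trapping by lead tetraacetate cyclisation: Pb(OAc)4, CaCO3, benzene, 80 °C gives the 6α,18-epoxy-14,15-dinorlabd-8(17)-en-13-one F2. Mukaiyama hydration (Co(acac)2, PhSiH3, O2) then gives the 8α-hydroxy ether F3. With no alkene left, RuCl3 (cat.)/NaIO4 oxidises the ether CH2 to the 8α-hydroxy-13-oxo-14,15-dinorlabdan-18,6α-olide F4. LiN(i-Pr)2 (2.2 equiv)/ClP(O)(OEt)2 gives the enol phosphate lithium alkoxide F5, and more LiN(i-Pr)2 gives the dilithium acetylide alkoxide F6, which is quenched with water. The fallback comes back to the route at 12.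

**Step 14 (selective opening of the peri lactone beside the butenolide).** Risks are epimerisation at the butenolide carbinol or re-closure of the 18,6α-lactone on acidification. The fallback sets out from 19 and opens the lactone before any base-sensitive group exists: KOH, MeOH/H2O, 60 °C, then acidification gives the trihydroxy acid ketal F7. Allyl bromide/Cs2CO3/DMF gives the allyl ester F8, and 1 M HCl/THF gives the α-hydroxy ketone allyl ester F9. Ph3P=C=C=O (1.05 equiv; the 6α-hydroxyl is hindered by the peri ester and the ring fusion) gives, through the ylide ester F10, the butenolide allyl ester F11. Pd(PPh3)4 (cat.)/morpholine, THF, 20 °C removes the allyl group under neutral conditions. The fallback comes back to the route at 25.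

## Further compounds

F1 | step 11 | lithium (13E)-alkenyl(butyl)dimethylaluminate derived from 13 | [Li+].CCCC[Al-](C)(C)/C=C(\C)CC[C@@H]1[C@@]2(C)CCC[C@@](C)(C3=O)[C@@H]2[C@@H](O3)C[C@@]1(C)O[Al](C)C
F2 | step 3 | 6α,18-epoxy-14,15-dinorlabd-8(17)-en-13-one | CC(=O)CC[C@@H]1[C@@]2(C)CCC[C@@](C)(C3)[C@@H]2[C@@H](O3)CC1=C
F3 | step 3 | 6α,18-epoxy-8α-hydroxy-14,15-dinorlabdan-13-one | CC(=O)CC[C@@H]1[C@@]2(C)CCC[C@@](C)(C3)[C@@H]2[C@@H](O3)C[C@@]1(C)O
F4 | step 3 | 8α-hydroxy-13-oxo-14,15-dinorlabdan-18,6α-olide | CC(=O)CC[C@@H]1[C@@]2(C)CCC[C@@](C)(C3=O)[C@@H]2[C@@H](O3)C[C@@]1(C)O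
F5 | step 3 | enol diethyl phosphate of F4 as its lithium 8-alkoxide | C=C(OP(=O)(OCC)OCC)CC[C@@H]1[C@@]2(C)CCC[C@@](C)(C3=O)[C@@H]2[C@@H](O3)C[C@@]1(C)O[Li]
F6 | step 3 | dilithium acetylide alkoxide of 12 | [Li]C#CCC[C@@H]1[C@@]2(C)CCC[C@@](C)(C3=O)[C@@H]2[C@@H](O3)C[C@@]1(C)O[Li]
F7 | step 14 | (13E)-6α,8α-dihydroxy-15-[(R)-hydroxy(2-methyl-1,3-dioxolan-2-yl)methyl]labd-13-en-18-oic acid | CC1(OCCO1)[C@H](O)C/C=C(\C)CC[C@@H]1[C@@]2(C)CCC[C@@](C)(C(=O)O)[C@@H]2[C@@H](O)C[C@@]1(C)O
F8 | step 14 | allyl ester of F7 | CC1(OCCO1)[C@H](O)C/C=C(\C)CC[C@@H]1[C@@]2(C)CCC[C@@](C)(C(=O)OCC=C)[C@@H]2[C@@H](O)C[C@@]1(C)O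
F9 | step 14 | allyl (13E)-6α,8α-dihydroxy-15-[(1R)-1-hydroxy-2-oxopropyl]labd-13-en-18-oate | CC(=O)[C@H](O)C/C=C(\C)CC[C@@H]1[C@@]2(C)CCC[C@@](C)(C(=O)OCC=C)[C@@H]2[C@@H](O)C[C@@]1(C)O
F10 | step 14 | (triphenylphosphoranylidene)acetate ester of F9 at the side-chain hydroxyl | CC(=O)[C@H](OC(=O)C=P(c1ccccc1)(c1ccccc1)c1ccccc1)C/C=C(\C)CC[C@@H]1[C@@]2(C)CCC[C@@](C)(C(=O)OCC=C)[C@@H]2[C@@H](O)C[C@@]1(C)O
F11 | step 14 | allyl ester of 25 | CC1=CC(=O)O[C@@H]1C/C=C(\C)CC[C@@H]1[C@@]2(C)CCC[C@@](C)(C(=O)OCC=C)[C@@H]2[C@@H](O)C[C@@]1(C)O
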